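The runs stem from a simulated flask on assumed constants, noise included.

I count the catalyst first.

the same everywhere: starting material 48 mM; reagent 144 mM; free catalyst 0.67 mM

| charge | protic impurity | stray impurity | remark |
|---|---|---|---|
| winter | 2.4 mM | 81 µM | the very flask that is asked about, followed so far |
| summer | 2.4 mM | 120 µM | run made earlier |
| flask | 2.40 mM | 81 µM |  |

| run | time / h | product / % |
|---|---|---|
| winter | 0.667 | 0 |
| winter | 2.00 | 0 |
| winter | 3.00 | 0.1 |
| winter | 5.00 | 1.6 |
| winter | 8.00 | 1.3 |
| winter | 10.0 | 3.5 |
| summer | 3.00 | 0 |
| summer | 6.00 | 1.4 |
| summer | 10.0 | 2.6 |
| summer | 12.0 | 3.9 |
| summer | 15.0 | 5.6 |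
| summer | 20.0 | 9.0 |

(standard deviation of a reading: 0.5 percentage points)

- factor on the rate of making product when 5.0% of the starting material are converted if free catalyst is charged twice over
- factor on the rate when 5.0% of the starting material are converted if free catalyst is charged at 6.0 mM instead

Both runs show a lag and then a rising rate, so I read product as made from intermediate that must first accumulate, at a rate that goes with free catalyst times intermediate. The two amounts I weigh are the charge of stray impurity and the charge of free catalyst. I treat the stray impurity as an active-site titrant that removes catalyst one for one before the mark, so the working share, the fraction of the catalyst charge that survives this titration, is 87.9% in this flask.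

The titrant is a fixed amount, so added catalyst all works. Doubling the charge therefore multiplies working catalyst by 2.14, and 6.0 mM multiplies it by 10.0. The charge of protic impurity equals 5.00% of the starting material, the same as the mark, so part of what counts as converted may be quenched substrate. No run reads that share, but more catalyst can shift it towards intermediate, so I hold my two factors as floors.

The forecast says 2.6 and 14, on the ground that “More catalyst lets intermediate outcompete quench”.

The flask gives 2.67 and 16.1, from this scheme:

    starting material + free catalyst ⇌ free catalyst + intermediate (K = 1.30, k = 17.0 L mol⁻¹ h⁻¹)
    reagent + free catalyst + intermediate → free catalyst + product (k = 1200 L² mol⁻² h⁻¹)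
    starting material + protic impurity → quenched substrate (k = 5.90 L mol⁻¹ h⁻¹)
    free catalyst + stray impurity → spent catalyst (k = 3300 L mol⁻¹ h⁻¹)

These are 1.25 and 1.60 times my floors, and at 0.200 d the flask holds 3.63% of the starting material as quenched substrate and 3.59% as intermediate. The summer run has a working share of 82.1%, lower than the 87.9% of the winter run, and at 10.0 h it reads 2.6% of product where the winter run reads 3.5% at 10.0 h, each reading with a scatter of 0.5 percentage points.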